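**Retrosynthetic overview**
1. Target ⇐ desilylation, dibenzoylation and acetonide/TBS removal from a bicyclic allylic chloride, itself made by invertive chlorination of the C2 allylic alcohol.
2. Allylic alcohol ⇐ face-selective 1,2-reduction of a cyclohexenone ⇐ acyclic dienone by ring-closing metathesis (C3=C4). This is the only carbocycle and it is closed after all other skeletal bonds.
3. Dienone ⇐ Weinreb amide + vinylmagnesium bromide (C2–C3 bond) ⇐ branched sugar lactone.
4. Key C–C disconnection: the C1–CH2O bond, made by crossed aldol of a sugar lactol with formaldehyde, which creates the quaternary carbinol C1.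
5. Lactol ⇐ D-gulono-1,4-lactone, which supplies the C1-O, C6 and C5 configurations; its 5,6-diol becomes the C4 vinyl group.

Assumption: D-gulono-1,4-lactone is taken as an inexpensive commercial chiral-pool lactone.
Carbocyclic compounds are described with the target's ring numbering (C1 quaternary carbinol, C2 CHCl, C3=C4, C5 CHOH, C6 CHOBz).

**Step 1**
Reactants: 1 D-gulono-1,4-lactone
Product: 2 2,3:5,6-di-O-isopropylidene-D-gulono-1,4-lactone
Conditions: Me2C(OMe)2, TsOH·H2O (cat.), acetone, rt
Reagents that add atoms: 2,2-dimethoxypropane, COC(C)(C)OC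
Why: Acid-catalysed acetonide formation (transacetalisation) under thermodynamic control ties up the cis-2,3-diol and the terminal 5,6-diol as dioxolanes without touching a stereocentre.

**Step 2**
Reactants: 2 2,3:5,6-di-O-isopropylidene-D-gulono-1,4-lactone
Product: 3 2,3-O-isopropylidene-D-gulono-1,4-lactone
Conditions: AcOH/H2O (7:3), rt
Reagents that add atoms: none
Why: Selective acetal hydrolysis works because the terminal 5,6-dioxolane hydrolyses much faster than the ring-fused 2,3-dioxolane.

**Step 3**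
Reactants: 3 2,3-O-isopropylidene-D-gulono-1,4-lactone
Product: 4 5,6-dideoxy-2,3-O-isopropylidene-L-lyxo-hex-5-enono-1,4-lactone (vinyl group and dioxolane all cis on the lactone ring)
Conditions: PPh3, I2, imidazole, toluene, 110 °C
Reagents that add atoms: none
Why: Garegg–Samuelsson olefination converts the vicinal diol, via the primary iodide and the secondary oxyphosphonium salt, into the terminal alkene by iodide-induced reductive elimination, which erases C5 and leaves C2–C4 unchanged.

**Step 4**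
Reactants: 4 5,6-dideoxy-2,3-O-isopropylidene-L-lyxo-hex-5-enono-1,4-lactone
Product: 5 5,6-dideoxy-2,3-O-isopropylidene-L-lyxo-hex-5-enofuranose (anomer mixture)
Conditions: i-Bu2AlH (1.1 equiv), CH2Cl2, −78 °C; aq. KNaC4H4O6 work-up
Reagents that add atoms: none
Why: Partial lactone reduction stops at the lactol because the tetrahedral aluminium hemiacetal is stable at −78 °C until work-up.

**Step 5**
Reactants: 5 5,6-dideoxy-2,3-O-isopropylidene-L-lyxo-hex-5-enofuranose; 6 formaldehyde
Product: 8 5,6-dideoxy-2-C-(hydroxymethyl)-2,3-O-isopropylidene-L-lyxo-hex-5-enofuranose, via open-chain aldol aldehyde 7 (not isolated)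
Conditions: 37% aq. HCHO, K2CO3, MeOH, 65 °C
Reagents that add atoms: formaldehyde, C=O
Why: Crossed aldol (Ho hydroxymethylation): K2CO3 enolises the ring-opened aldehyde at C-2, its only enolisable position, the enolate adds to formaldehyde, and because the aldol is reversible and only the adduct with the formyl group cis to C-4 can close to the cis-fused furanose, one configuration results at the new quaternary carbon (C1 of the target).

**Step 6**
Reactants: 8 5,6-dideoxy-2-C-(hydroxymethyl)-2,3-O-isopropylidene-L-lyxo-hex-5-enofuranose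
Product: 9 2-C-[(tert-butyldimethylsilyloxy)methyl]-5,6-dideoxy-2,3-O-isopropylidene-L-lyxo-hex-5-enofuranose
Conditions: TBSCl (1.1 equiv), imidazole, DMF, 0 °C
Reagents that add atoms: tert-butyldimethylsilyl chloride, CC(C)(C)[Si](C)(C)Cl
Why: Silyl ether formation is selective for the primary alcohol over the hindered hemiacetal hydroxyl, which must stay free for the next oxidation.

**Step 7**
Reactants: 9 2-C-[(tert-butyldimethylsilyloxy)methyl]-5,6-dideoxy-2,3-O-isopropylidene-L-lyxo-hex-5-enofuranose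
Product: 10 2-C-[(tert-butyldimethylsilyloxy)methyl]-5,6-dideoxy-2,3-O-isopropylidene-L-lyxo-hex-5-enono-1,4-lactone
Conditions: DMP, CH2Cl2, rt
Reagents that add atoms: none
Why: Dess–Martin oxidation of the lactol gives the lactone under near-neutral conditions that spare the TBS ether, the acetonide and the alkene.

**Step 8**
Reactants: 10 2-C-[(tert-butyldimethylsilyloxy)methyl]-5,6-dideoxy-2,3-O-isopropylidene-L-lyxo-hex-5-enono-1,4-lactone
Product: 11 2-C-[(tert-butyldimethylsilyloxy)methyl]-5,6-dideoxy-2,3-O-isopropylidene-N-methoxy-N-methyl-L-lyxo-hex-5-enonamide (free 4-OH)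
Conditions: MeNH(OMe)·HCl, i-PrMgCl (premixed), THF, −20 → 0 °C; aq. NH4Cl
Reagents that add atoms: N,O-dimethylhydroxylamine hydrochloride, CNOC.Cl
Why: Weinreb aminolysis of the lactone by the chloromagnesium amide ClMgN(OMe)Me opens the ring and frees only the C-4 hydroxyl, which distinguishes it from the oxygen that will later sit on the former carbonyl carbon.

**Step 9**
Reactants: 11 2-C-[(tert-butyldimethylsilyloxy)methyl]-5,6-dideoxy-2,3-O-isopropylidene-N-methoxy-N-methyl-L-lyxo-hex-5-enonamide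
Product: 12 the 4-O-triisopropylsilyl ether of 11
Conditions: TIPSOTf, 2,6-lutidine, CH2Cl2, −78 → 0 °C
Reagents that add atoms: triisopropylsilyl trifluoromethanesulfonate, CC(C)[Si](OS(=O)(=O)C(F)(F)F)(C(C)C)C(C)C
Why: Silylation with the reactive triflate protects the secondary allylic alcohol quickly, blocks relactonisation, and installs the one silyl group meant to outlast the later acidic methanolysis.

**Step 10**
Reactants: 12 the 4-O-triisopropylsilyl Weinreb amide; 13 vinylmagnesium bromide
Product: 14 acyclic dienone: 1-{4-[(tert-butyldimethylsilyloxy)methyl]-2,2-dimethyl-5-[1-(triisopropylsilyloxy)prop-2-en-1-yl]-1,3-dioxolan-4-yl}prop-2-en-1-one (acryloyl and silyloxyallyl arms cis on the dioxolane, configuration as in 12)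
Conditions: THF, 0 °C → rt; inverse quench into cold aq. NH4Cl
Reagents that add atoms: vinylmagnesium bromide, C=C[Mg]Br
Why: Weinreb ketone synthesis: the five-membered N,O-chelated magnesium adduct holds until the quench, so a single vinyl group is delivered and the enone appears only on work-up.

**Step 11**
Reactants: 14 acyclic dienone
Product: 15 acetonide-protected cyclohexenone (C2 ketone, C3=C4, cis-fused O1/O6 acetonide, 1-CH2OTBS, 5-OTIPS trans to O6)
Conditions: second-generation Grubbs catalyst RuCl2(=CHPh)(PCy3)(H2IMes) (5 mol %), CH2Cl2 (5 mM), 40 °C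
Reagents that add atoms: none
Why: Ring-closing metathesis is favoured because the cis-dioxolane holds the two vinyl-bearing arms on the same face, six-membered ring closure is fast and ethene is lost.

**Step 12**
Reactants: 15 acetonide-protected cyclohexenone
Product: 16 allylic alcohol (2-OH cis to O1 and O6; otherwise as 15)
Conditions: NaBH4, CeCl3·7H2O, MeOH, −78 °C
Reagents that add atoms: none
Why: Luche 1,2-reduction: hydride attacks the carbonyl anti to the adjacent C1–O bond and from the face opposite the cis-fused dioxolane, which sets C2 with the hydroxyl cis to O1.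

**Step 13**
Reactants: 16 allylic alcohol
Product: 17 allylic chloride (2-Cl trans to O1; acetonide, TBS and TIPS groups intact)
Conditions: PPh3, Cl3CC(O)CCl3, CH2Cl2, 0 °C → rt
Reagents that add atoms: hexachloroacetone, ClC(Cl)(Cl)C(=O)C(Cl)(Cl)Cl
Why: Appel-type chlorination: chloride displaces the oxyphosphonium group in an SN2 step at low temperature, so C2 is inverted and chlorine ends trans to O1 as in the target (2R), and this reagent pair is chosen because it gives little allylic transposition.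

**Step 14**
Reactants: 17 allylic chloride
Product: 18 (1R,2R,5S,6R)-2-chloro-1-(hydroxymethyl)-5-(triisopropylsilyloxy)cyclohex-3-ene-1,6-diol
Conditions: CSA (cat.), MeOH, rt → 40 °C
Reagents that add atoms: none
Why: Acid-catalysed transacetalisation and methanolysis remove the acetonide and the primary TBS ether, while the bulkier secondary TIPS ether solvolyses far more slowly and stays to mask O5.

**Step 15**
Reactants: 18 chloro triol
Product: 19 [(1R,2R,5S,6R)-6-(benzoyloxy)-2-chloro-1-hydroxy-5-(triisopropylsilyloxy)cyclohex-3-en-1-yl]methyl benzoate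
Conditions: BzCl (2.5 equiv), pyridine, DMAP (cat.), CH2Cl2, 0 °C → rt
Reagents that add atoms: benzoyl chloride, O=C(Cl)c1ccccc1
Why: DMAP-catalysed acylation esterifies the primary and the secondary hydroxyl, while the tertiary C1 hydroxyl is too hindered to react and O5 is still silylated.

**Step 16**
Reactants: 19 TIPS-protected dibenzoate
Product: 20 [(1R,2R,5S,6R)-6-(benzoyloxy)-2-chloro-1,5-dihydroxycyclohex-3-en-1-yl]methyl benzoate (CNP0326102.1)
Conditions: HF·pyridine, pyridine/THF, 0 °C → rt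
Reagents that add atoms: none
Why: Fluoride-mediated desilylation under acidic buffered conditions frees the C5 hydroxyl without base, which avoids benzoate migration and epoxide formation from the chlorohydrin.

**Compound list**
1 | D-gulono-1,4-lactone | O=C1[C@H](O)[C@H](O)[C@H]([C@H](O)CO)O1 | starting material
2 | 2,3:5,6-di-O-isopropylidene-D-gulono-1,4-lactone | O=C1[C@@H]2OC(C)(C)O[C@@H]2[C@H]([C@H]3COC(C)(C)O3)O1 | intermediate
3 | 2,3-O-isopropylidene-D-gulono-1,4-lactone | O=C1[C@@H]2OC(C)(C)O[C@@H]2[C@H]([C@H](O)CO)O1 | intermediate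
4 | 5,6-dideoxy-2,3-O-isopropylidene-L-lyxo-hex-5-enono-1,4-lactone | O=C1[C@@H]2OC(C)(C)O[C@@H]2[C@H](C=C)O1 | intermediate
5 | 5,6-dideoxy-2,3-O-isopropylidene-L-lyxo-hex-5-enofuranose (anomer mixture) | OC1[C@@H]2OC(C)(C)O[C@@H]2[C@H](C=C)O1 | intermediate
6 | formaldehyde | C=O | starting material
7 | open-chain aldol aldehyde (5,6-dideoxy-2-C-(hydroxymethyl)-2,3-O-isopropylidene-aldehydo-L-lyxo-hex-5-enose) | O=C[C@]1(CO)OC(C)(C)O[C@@H]1[C@@H](O)C=C | intermediate
8 | 5,6-dideoxy-2-C-(hydroxymethyl)-2,3-O-isopropylidene-L-lyxo-hex-5-enofuranose | OC1[C@]2(CO)OC(C)(C)O[C@@H]2[C@H](C=C)O1 | intermediate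
9 | 2-C-[(tert-butyldimethylsilyloxy)methyl]-5,6-dideoxy-2,3-O-isopropylidene-L-lyxo-hex-5-enofuranose | OC1[C@]2(CO[Si](C)(C)C(C)(C)C)OC(C)(C)O[C@@H]2[C@H](C=C)O1 | intermediate
10 | 2-C-[(tert-butyldimethylsilyloxy)methyl]-5,6-dideoxy-2,3-O-isopropylidene-L-lyxo-hex-5-enono-1,4-lactone | O=C1[C@]2(CO[Si](C)(C)C(C)(C)C)OC(C)(C)O[C@@H]2[C@H](C=C)O1 | intermediate
11 | 2-C-[(tert-butyldimethylsilyloxy)methyl]-5,6-dideoxy-2,3-O-isopropylidene-N-methoxy-N-methyl-L-lyxo-hex-5-enonamide | CON(C)C(=O)[C@]1(CO[Si](C)(C)C(C)(C)C)OC(C)(C)O[C@@H]1[C@@H](O)C=C | intermediate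
12 | 4-O-triisopropylsilyl ether of 11 | CON(C)C(=O)[C@]1(CO[Si](C)(C)C(C)(C)C)OC(C)(C)O[C@@H]1[C@@H](O[Si](C(C)C)(C(C)C)C(C)C)C=C | intermediate
13 | vinylmagnesium bromide | C=C[Mg]Br | starting material
14 | acyclic dienone (acryloyl and silyloxyallyl arms cis on the dioxolane) | C=CC(=O)[C@]1(CO[Si](C)(C)C(C)(C)C)OC(C)(C)O[C@@H]1[C@@H](O[Si](C(C)C)(C(C)C)C(C)C)C=C | intermediate
15 | acetonide-protected cyclohexenone (C2 ketone, 5-OTIPS trans to O6) | O=C1C=C[C@H](O[Si](C(C)C)(C(C)C)C(C)C)[C@H]2OC(C)(C)O[C@@]12CO[Si](C)(C)C(C)(C)C | intermediate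
16 | allylic alcohol (2-OH cis to O1) | O[C@H]1C=C[C@H](O[Si](C(C)C)(C(C)C)C(C)C)[C@H]2OC(C)(C)O[C@@]12CO[Si](C)(C)C(C)(C)C | intermediate
17 | allylic chloride (2-Cl trans to O1) | Cl[C@@H]1C=C[C@H](O[Si](C(C)C)(C(C)C)C(C)C)[C@H]2OC(C)(C)O[C@@]12CO[Si](C)(C)C(C)(C)C | intermediate
18 | (1R,2R,5S,6R)-2-chloro-1-(hydroxymethyl)-5-(triisopropylsilyloxy)cyclohex-3-ene-1,6-diol | OC[C@]1(O)[C@H](Cl)C=C[C@H](O[Si](C(C)C)(C(C)C)C(C)C)[C@H]1O | intermediate
19 | [(1R,2R,5S,6R)-6-(benzoyloxy)-2-chloro-1-hydroxy-5-(triisopropylsilyloxy)cyclohex-3-en-1-yl]methyl benzoate | O=C(OC[C@]1(O)[C@H](Cl)C=C[C@H](O[Si](C(C)C)(C(C)C)C(C)C)[C@H]1OC(=O)c1ccccc1)c1ccccc1 | intermediate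
20 | [(1R,2R,5S,6R)-6-(benzoyloxy)-2-chloro-1,5-dihydroxycyclohex-3-en-1-yl]methyl benzoate | O=C(OC[C@]1(O)[C@H](Cl)C=C[C@H](O)[C@H]1OC(=O)c1ccccc1)c1ccccc1 | target

**Totals and risk**
Total step count: 16. Longest linear sequence: 16 steps (fully linear from 1).

The three steps most likely to fail:

Step 8 (Weinreb opening of the hindered α-quaternary lactone; the γ-hydroxy amide can relactonise). The fallback sets out from lactol 9 and comes back at dienone 14. Lactol 9 is treated with vinylmagnesium bromide 13 (THF, 0 °C → rt) to give the ring-opened divinyl diol F1 as an epimer mixture at the new carbinol. The less hindered carbinol, which is flanked by a CH and not by the quaternary carbon, is silylated with TIPSOTf (1.05 equiv)/2,6-lutidine at −78 °C to give the mono-TIPS ether F2. Dess–Martin oxidation of the remaining hindered allylic alcohol converges both epimers on 14.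

Step 12 (facial selectivity of the 1,2-reduction next to a quaternary centre). The fallback sets out from enone 15 and comes back at 16. If hydride is delivered from the acetonide face, the product is the C2-epimeric allylic alcohol F3 (2-OH trans to O1). Mitsunobu inversion of F3 with 4-nitrobenzoic acid, PPh3 and DIAD gives the inverted 4-nitrobenzoate F4 (2-O cis to O1), and K2CO3/MeOH methanolysis of F4 gives 16.

Step 13 (SN2 chlorination at an allylic carbon next to a quaternary centre; allylic transposition or elimination may compete). The fallback sets out from 16 and comes back at 19. It replaces the intermolecular displacement of an oxyphosphonium group by opening of a cyclic sulfate.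
- Alcohol 16 is protected with 4-methoxybenzyl trichloroacetimidate (cat. CSA, CH2Cl2) as the 2-O-(4-methoxybenzyl) ether F5.
- CSA/MeOH removes the acetonide and TBS group to give the PMB-protected triol F6.
- BzCl/pyridine/DMAP gives the PMB-protected dibenzoate F7.
- DDQ (CH2Cl2/pH 7 buffer) frees the cis-1,2-diol dibenzoate F8.
- SOCl2/Et3N gives the 1,2-cyclic sulfite F9, which RuCl3 (cat.)/NaIO4 (MeCN/H2O, 0 °C, short contact) oxidises to the 1,2-cyclic sulfate F10.
- LiCl in DMF opens F10 at the secondary allylic carbon with inversion to the lithium 1-O-sulfate F11, and brief hydrolysis (cat. H2SO4, H2O/THF) gives 19.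

**Further compounds**
F1 | step 8 | ring-opened divinyl diol from 9 (epimer mixture at the new carbinol) | C=CC(O)[C@]1(CO[Si](C)(C)C(C)(C)C)OC(C)(C)O[C@@H]1[C@@H](O)C=C
F2 | step 8 | mono-TIPS ether of F1 at the less hindered carbinol | C=CC(O)[C@]1(CO[Si](C)(C)C(C)(C)C)OC(C)(C)O[C@@H]1[C@@H](O[Si](C(C)C)(C(C)C)C(C)C)C=C
F3 | step 12 | C2-epimer of 16 (2-OH trans to O1) | O[C@@H]1C=C[C@H](O[Si](C(C)C)(C(C)C)C(C)C)[C@H]2OC(C)(C)O[C@@]12CO[Si](C)(C)C(C)(C)C
F4 | step 12 | 2-O-(4-nitrobenzoyl) derivative of 16 | O=C(O[C@H]1C=C[C@H](O[Si](C(C)C)(C(C)C)C(C)C)[C@H]2OC(C)(C)O[C@@]12CO[Si](C)(C)C(C)(C)C)c1ccc(cc1)[N+](=O)[O-]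
F5 | step 13 | 2-O-(4-methoxybenzyl) ether of 16 | COc1ccc(CO[C@H]2C=C[C@H](O[Si](C(C)C)(C(C)C)C(C)C)[C@H]3OC(C)(C)O[C@@]23CO[Si](C)(C)C(C)(C)C)cc1
F6 | step 13 | 2-O-PMB 5-O-TIPS triol (1-OH, 6-OH, CH2OH free) | COc1ccc(CO[C@H]2C=C[C@H](O[Si](C(C)C)(C(C)C)C(C)C)[C@@H](O)[C@]2(O)CO)cc1
F7 | step 13 | 2-O-PMB 5-O-TIPS dibenzoate | COc1ccc(CO[C@H]2C=C[C@H](O[Si](C(C)C)(C(C)C)C(C)C)[C@@H](OC(=O)c3ccccc3)[C@]2(O)COC(=O)c2ccccc2)cc1
F8 | step 13 | cis-1,2-diol dibenzoate (5-O-TIPS) | O[C@H]1C=C[C@H](O[Si](C(C)C)(C(C)C)C(C)C)[C@@H](OC(=O)c2ccccc2)[C@]1(O)COC(=O)c1ccccc1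
F9 | step 13 | 1,2-cyclic sulfite of F8 | O=S1O[C@H]2C=C[C@H](O[Si](C(C)C)(C(C)C)C(C)C)[C@@H](OC(=O)c3ccccc3)[C@@]2(COC(=O)c4ccccc4)O1
F10 | step 13 | 1,2-cyclic sulfate of F8 | O=S1(=O)O[C@H]2C=C[C@H](O[Si](C(C)C)(C(C)C)C(C)C)[C@@H](OC(=O)c3ccccc3)[C@@]2(COC(=O)c4ccccc4)O1
F11 | step 13 | lithium 1-O-sulfate of 19 | [Li+].[O-]S(=O)(=O)O[C@@]1(COC(=O)c2ccccc2)[C@H](Cl)C=C[C@H](O[Si](C(C)C)(C(C)C)C(C)C)[C@H]1OC(=O)c1ccccc1
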